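Ring B (B1 = aryl-ether carbon, B2 = C–OH, B3/B4 = prenyl carbons, B5/B6 = C–OMe) is a 4-methoxyphenol: B2–OH sits para to B5–OMe. A Dötz benzannulation delivers exactly this pattern, so ring B is cut into an alkoxy(alkenyl)carbene chromium complex (B5, B6, B1), one CO ligand (B2) and symmetric diprenylacetylene (B3, B4). One operation forms B5–B4, B3–B2 and B2–B1, closes the ring and leaves B2–OH free while B5 is already methylated. The precursor is pentacarbonyl[methoxy(1-methoxyethenyl)carbene]chromium. The lone ring hydrogen (B1) is then oxygenated and joined to ring A by a Pd-catalysed C–O coupling.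

Key step: step 3

Remark on the chemistry: the target has no stereocentre and both alkenes are prenyl units without E/Z isomerism, so no stereocontrol is needed. Hapticity cannot be written in SMILES, so the η6-arene complex 10 is given as arene plus Cr(CO)3 fragment, and metal–CO bonds are drawn as formal double bonds.

Step 1
Reactants: 1 methyl vinyl ether; 2 hexacarbonylchromium, Cr(CO)6
Product: 5 pentacarbonyl[methoxy(1-methoxyethenyl)carbene]chromium, via 1-methoxyethenyllithium 3 (not isolated), via lithium acylchromate 4 (not isolated)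
Conditions: t-BuLi, THF, −78 to 0 °C; Cr(CO)6, THF, −78 °C to rt; Me3OBF4, CH2Cl2, 0 °C
Reagents that add atoms: trimethyloxonium tetrafluoroborate (Me3OBF4), C[O+](C)C.F[B-](F)(F)F
Why: Alpha-lithiation of the vinyl ether, addition of the vinyllithium to a CO ligand and O-methylation of the acylmetalate is the classical Fischer carbene synthesis, and the alpha-methoxy group should stabilise the alkenylcarbene against polymerisation much as an alpha-alkyl group does.

Step 2
Reactants: 6 acetylene; 7 prenyl bromide (1-bromo-3-methylbut-2-ene)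
Product: 9 2,9-dimethyldeca-2,8-dien-5-yne (diprenylacetylene), via acetylene bis-Grignard reagent 8 (not isolated)
Conditions: EtMgBr (2 equiv), Et2O, 0 °C to reflux; then CuCl (10 mol %), 7 (2.2 equiv), THF, 45 °C
Reagents that add atoms: none
Why: Copper-catalysed allylation of an alkynyl Grignard reagent should join both acetylide termini to the unhindered primary carbon of prenyl bromide, giving the linear skipped dienyne.

Step 3
Reactants: 5 pentacarbonyl[methoxy(1-methoxyethenyl)carbene]chromium; 9 diprenylacetylene
Product: 11 4,5-dimethoxy-2,3-bis(3-methylbut-2-en-1-yl)phenol, via arene tricarbonylchromium complex 10 (not isolated)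
Conditions: 9 (1.5 equiv), THF, 50 °C, argon; then air, daylight, Et2O, rt
Reagents that add atoms: none
Why: Thermal loss of one CO ligand from 5 lets the alkyne coordinate and insert into the Cr=C bond to give a vinylcarbene, CO insertion converts this into a chromium-bound vinylketene, and 6π-electrocyclisation followed by keto–enol tautomerisation gives the phenol on Cr(CO)3, which air and light strip off. This is the Dötz benzannulation in its precedented form with alpha-alkoxyalkenyl carbene complexes and internal dialkylalkynes, which furnishes 4-alkoxyphenols. Ring B is closed by electrocyclic B2–B1 bond formation in the dienylketene, after B5–B4 and B3–B2 have been made by the alkyne and CO insertions (a formal [3+2+1] assembly); no stereocentre is created. Because the carbene carbon arrives as C–OMe (B5) and the inserted CO ends as the free C–OH (B2), the para oxygen pair is differentiated by the reaction itself, and the symmetric alkyne removes any regiochemical question. The selectivity needed is benzannulation over cyclopentannulation, furan or cyclobutenone formation, which chromium, an alkenyl (not aryl) carbene, the donor solvent THF and moderate temperature favour. The isolated trisubstituted prenyl alkenes are poor ligands and could cyclopropanate only with prohibitive strain, and mild aerobic decomplexation should avoid oxidation to the quinone.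

Step 4
Reactants: 11 4,5-dimethoxy-2,3-bis(3-methylbut-2-en-1-yl)phenol
Product: 12 1,2-dimethoxy-5-(methoxymethoxy)-3,4-bis(3-methylbut-2-en-1-yl)benzene
Conditions: NaH, MOMCl, THF, 0 °C to rt
Reagents that add atoms: chloromethyl methyl ether (MOMCl), COCCl
Why: Williamson-type O-alkylation of the sodium phenoxide with the reactive chloromethyl ether installs an acetal that is stable to organolithiums and directs the next metalation.

Step 5
Reactants: 12 1,2-dimethoxy-5-(methoxymethoxy)-3,4-bis(3-methylbut-2-en-1-yl)benzene
Product: 15 2,3-dimethoxy-6-(methoxymethoxy)-4,5-bis(3-methylbut-2-en-1-yl)phenol, via aryllithium 13 (not isolated), via lithium aryltrimethoxyborate 14 (not isolated)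
Conditions: n-BuLi, TMEDA, THF, −20 to 0 °C; B(OMe)3, −78 °C to rt; 30% aq. H2O2, 0 °C to rt
Reagents that add atoms: hydrogen peroxide, OO
Why: Directed ortho-metalation should remove the only ring hydrogen (B1), which lies between the coordinating OMOM and OMe groups, faster than the benzylic–allylic CH2 hydrogens, and oxidation of the derived borate (1,2-aryl shift from boron to oxygen) gives the phenol without affecting the unactivated alkenes.

Step 6
Reactants: 16 methyl 2,4,6-trihydroxybenzoate
Product: 17 methyl 2-hydroxy-4,6-bis(methoxymethoxy)benzoate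
Conditions: MOMCl (2.1 equiv), i-Pr2NEt (2.5 equiv), CH2Cl2, 0 °C to rt
Reagents that add atoms: chloromethyl methyl ether (MOMCl), COCCl
Why: Chemoselective O-alkylation under amine-base conditions should protect the 4-OH and one ortho OH while the remaining ortho OH, held in a hydrogen bond to the ester carbonyl, stays free.

Step 7
Reactants: 17 methyl 2-hydroxy-4,6-bis(methoxymethoxy)benzoate
Product: 18 methyl 2,4-bis(methoxymethoxy)-6-(trifluoromethanesulfonyloxy)benzoate
Conditions: Tf2O, pyridine, CH2Cl2, 0 °C
Reagents that add atoms: trifluoromethanesulfonic anhydride (Tf2O), O=S(=O)(OS(=O)(=O)C(F)(F)F)C(F)(F)F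
Why: O-Sulfonylation of the chelated phenol under pyridine buffering gives an aryl triflate, a cross-coupling electrophile activated by the ortho ester.

Step 8
Reactants: 15 2,3-dimethoxy-6-(methoxymethoxy)-4,5-bis(3-methylbut-2-en-1-yl)phenol; 18 methyl 2,4-bis(methoxymethoxy)-6-(trifluoromethanesulfonyloxy)benzoate
Product: 19 methyl 2-[2,3-dimethoxy-6-(methoxymethoxy)-4,5-bis(3-methylbut-2-en-1-yl)phenoxy]-4,6-bis(methoxymethoxy)benzoate
Conditions: Pd(OAc)2 (5 mol %), tBuXPhos (2-di-tert-butylphosphino-2′,4′,6′-triisopropylbiphenyl, 8 mol %), K3PO4, toluene, 100 °C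
Reagents that add atoms: none
Why: Buchwald–Hartwig-type Pd-catalysed C–O cross-coupling pairs the favourable partners, an electron-poor ortho-ester aryl triflate for oxidative addition and an electron-rich phenoxide, with the bulky di-tert-butylbiarylphosphine promoting C–O reductive elimination and the weak base K3PO4 sparing ester, acetals and triflate.

Step 9
Reactants: 19 methyl 2-[2,3-dimethoxy-6-(methoxymethoxy)-4,5-bis(3-methylbut-2-en-1-yl)phenoxy]-4,6-bis(methoxymethoxy)benzoate
Product: 20 4-methylhydroatrovirinone, methyl 2,4-dihydroxy-6-[2-hydroxy-5,6-dimethoxy-3,4-bis(3-methylbut-2-en-1-yl)phenoxy]benzoate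
Conditions: HCl (2 M in MeOH), 35–40 °C
Reagents that add atoms: none
Why: Acid-catalysed transacetalisation of the three aryl MOM ethers to dimethoxymethane in methanol should free the phenols under conditions mild enough to leave the methyl ester, the diaryl ether and the prenyl alkenes intact.

Compound list
1 | methyl vinyl ether | COC=C | starting material
2 | hexacarbonylchromium, Cr(CO)6 | O=C=[Cr](=C=O)(=C=O)(=C=O)(=C=O)=C=O | starting material
3 | 1-methoxyethenyllithium | C=C([Li])OC | intermediate
4 | lithium pentacarbonyl[(1-methoxyethenyl)(oxido)carbene]chromate | [Li+].[O-]C(C(OC)=C)=[Cr](=C=O)(=C=O)(=C=O)(=C=O)=C=O | intermediate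
5 | pentacarbonyl[methoxy(1-methoxyethenyl)carbene]chromium | COC(C(OC)=C)=[Cr](=C=O)(=C=O)(=C=O)(=C=O)=C=O | intermediate
6 | acetylene | C#C | starting material
7 | prenyl bromide (1-bromo-3-methylbut-2-ene) | CC(C)=CCBr | starting material
8 | ethyne-1,2-diylbis(magnesium bromide) | Br[Mg]C#C[Mg]Br | intermediate
9 | 2,9-dimethyldeca-2,8-dien-5-yne (diprenylacetylene) | CC(C)=CCC#CCC=C(C)C | intermediate
10 | tricarbonyl[η6-4,5-dimethoxy-2,3-bis(3-methylbut-2-en-1-yl)phenol]chromium | COc1cc(O)c(CC=C(C)C)c(CC=C(C)C)c1OC.O=C=[Cr](=C=O)=C=O | intermediate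
11 | 4,5-dimethoxy-2,3-bis(3-methylbut-2-en-1-yl)phenol | COc1cc(O)c(CC=C(C)C)c(CC=C(C)C)c1OC | intermediate
12 | 1,2-dimethoxy-5-(methoxymethoxy)-3,4-bis(3-methylbut-2-en-1-yl)benzene | COCOc1cc(OC)c(OC)c(CC=C(C)C)c1CC=C(C)C | intermediate
13 | [2,3-dimethoxy-6-(methoxymethoxy)-4,5-bis(3-methylbut-2-en-1-yl)phenyl]lithium | [Li]c1c(OCOC)c(CC=C(C)C)c(CC=C(C)C)c(OC)c1OC | intermediate
14 | lithium [2,3-dimethoxy-6-(methoxymethoxy)-4,5-bis(3-methylbut-2-en-1-yl)phenyl]trimethoxyborate | [Li+].CO[B-](OC)(OC)c1c(OCOC)c(CC=C(C)C)c(CC=C(C)C)c(OC)c1OC | intermediate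
15 | 2,3-dimethoxy-6-(methoxymethoxy)-4,5-bis(3-methylbut-2-en-1-yl)phenol | COCOc1c(O)c(OC)c(OC)c(CC=C(C)C)c1CC=C(C)C | intermediate
16 | methyl 2,4,6-trihydroxybenzoate | COC(=O)c1c(O)cc(O)cc1O | starting material
17 | methyl 2-hydroxy-4,6-bis(methoxymethoxy)benzoate | COCOc1cc(O)c(C(=O)OC)c(OCOC)c1 | intermediate
18 | methyl 2,4-bis(methoxymethoxy)-6-(trifluoromethanesulfonyloxy)benzoate | COCOc1cc(OCOC)c(C(=O)OC)c(OS(=O)(=O)C(F)(F)F)c1 | intermediate
19 | methyl 2-[2,3-dimethoxy-6-(methoxymethoxy)-4,5-bis(3-methylbut-2-en-1-yl)phenoxy]-4,6-bis(methoxymethoxy)benzoate | COC(=O)c1c(OCOC)cc(OCOC)cc1Oc1c(OCOC)c(CC=C(C)C)c(CC=C(C)C)c(OC)c1OC | intermediate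
20 | 4-methylhydroatrovirinone | COC(=O)c1c(O)cc(O)cc1Oc1c(O)c(CC=C(C)C)c(CC=C(C)C)c(OC)c1OC | target

Total steps: 9. Longest linear sequence: 6 steps (steps 1, 3, 4, 5, 8, 9).

Steps most likely to fail

Step 3. The vinylcarbene and vinylketene intermediates may divert into cyclopentannulation, furan or cyclobutenone pathways, the carbene complex may decompose before it takes up the alkyne, or decomplexation may over-oxidise the product. The fallback builds ring B without any annulation, by twofold cross-coupling on a preformed arene; it sets out from prenyl bromide 7 and returns to the route at 12. The known, purchased 2,3-dibromo-4,5-dimethoxybenzaldehyde F1 would undergo Baeyer–Villiger oxidation (mCPBA, CH2Cl2) to 2,3-dibromo-4,5-dimethoxyphenyl formate F2. Methanolysis (K2CO3, MeOH) would give 2,3-dibromo-4,5-dimethoxyphenol F3, and NaH/MOMCl would give 1,2-dibromo-3,4-dimethoxy-6-(methoxymethoxy)benzene F4. Zinc insertion into 7 (Zn, LiCl, THF) would give bromo(3-methylbut-2-en-1-yl)zinc F5. A twofold linear-selective Negishi coupling of F4 with F5 (Pd(OAc)2, CPhos, THF) should install both prenyl groups and give 12.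

Step 8. The phenoxide may cleave the triflate at sulfur, or C–O reductive elimination may be slow at the doubly ortho-substituted phenoxide, so that hydrodetriflation wins. The fallback reverses the polarity of the ether-forming step; it sets out from 12 and 17 and returns at 19. Lithiation of 12 to 13 and borylation to 14 as in step 5, but with aqueous NH4Cl work-up in place of oxidation, would give [2,3-dimethoxy-6-(methoxymethoxy)-4,5-bis(3-methylbut-2-en-1-yl)phenyl]boronic acid F6. Chan–Lam oxidative coupling of F6 with the free hydroxyl of 17 (Cu(OAc)2, pyridine, 4 Å molecular sieves, CH2Cl2, air, rt) should give 19, making triflate 18 unnecessary.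

Step 9. Once B2–OH is free, acid may cyclise it onto the neighbouring B3 prenyl alkene (chroman formation), or methanol may add to the alkenes before all three acetals are gone. The fallback replaces hydrolysis by an acetal-to-silyl-ether exchange with no Brønsted acid; it sets out from 19 and returns at 20. TMSOTf and 2,2′-bipyridyl in CH2Cl2 at 0 °C convert aryl MOM ethers into aryl silyl ethers through bipyridinium intermediates, and would give methyl 2-[2,3-dimethoxy-4,5-bis(3-methylbut-2-en-1-yl)-6-(trimethylsilyloxy)phenoxy]-4,6-bis(trimethylsilyloxy)benzoate F7. Water at rt during work-up should cleave F7 to 20.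

Further compounds
F1 | step 3 | 2,3-dibromo-4,5-dimethoxybenzaldehyde | COc1cc(C=O)c(Br)c(Br)c1OC
F2 | step 3 | 2,3-dibromo-4,5-dimethoxyphenyl formate | COc1cc(OC=O)c(Br)c(Br)c1OC
F3 | step 3 | 2,3-dibromo-4,5-dimethoxyphenol | COc1cc(O)c(Br)c(Br)c1OC
F4 | step 3 | 1,2-dibromo-3,4-dimethoxy-6-(methoxymethoxy)benzene | COCOc1cc(OC)c(OC)c(Br)c1Br
F5 | step 3 | bromo(3-methylbut-2-en-1-yl)zinc | CC(C)=CC[Zn]Br
F6 | step 8 | [2,3-dimethoxy-6-(methoxymethoxy)-4,5-bis(3-methylbut-2-en-1-yl)phenyl]boronic acid | COCOc1c(B(O)O)c(OC)c(OC)c(CC=C(C)C)c1CC=C(C)C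
F7 | step 9 | methyl 2-[2,3-dimethoxy-4,5-bis(3-methylbut-2-en-1-yl)-6-(trimethylsilyloxy)phenoxy]-4,6-bis(trimethylsilyloxy)benzoate | COC(=O)c1c(O[Si](C)(C)C)cc(O[Si](C)(C)C)cc1Oc1c(O[Si](C)(C)C)c(CC=C(C)C)c(CC=C(C)C)c(OC)c1OC
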